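**Plan**

- Numbering: dihydrobenzofuran O1, C2, C3, C3a, C4–C7, C7a (benzo ring = ring A); guaiacyl ring = ring B; glycerol chain C7'–C8'–C9' on C5.
- Retrosynthesis: both CH2OH groups (on C3 and C9') are traced back to vinyl groups. C7'–C8' is cut (alkoxyallylboration of a C5 aldehyde). The heterocycle is cut at O1–C7a and C2–C3, giving O-benzylvanillin and a (Z)-γ-aryl allylboronate built on methyl 4-fluoro-3-methoxybenzoate.
- Enabling feature: C5 of ring A, the carbon that later carries the glycerol chain, is para to C7a, so as an ester it activates a fluoride at C7a towards the C2 alkoxide. C3 carries a one-carbon arm that can be a vinyl group, so C3 can be the γ-carbon of an allylboronate.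
- Forward: ring A is armed (C–H borylation, cis-chlorovinyl, allylboronate); the furan ring closes in the annulation with the ring B aldehyde; then ester to aldehyde, a second allylboration for the chain, one double oxidative cleavage/reduction, and hydrogenolysis.
- Stereochemistry: C2 from (R)-TRIP and C3 from the Z geometry of the boronate (chair, syn adduct, trans ring). C7' from the same catalyst and C8' from the E geometry of the γ-benzyloxyallylboronate (anti adduct, erythro chain).

Key step: step 4

Assumption: (R)-TRIP is taken to deliver the allyl unit to the aldehyde face that gives the R carbinol with simple aryl aldehydes; if the sense proved opposite, (S)-TRIP would be used in steps 4 and 9.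

**Route**

Step 1
Reactants: 1 methyl 4-fluoro-3-methoxybenzoate; 2 bis(pinacolato)diboron
Product: 3 methyl 4-fluoro-3-methoxy-5-(4,4,5,5-tetramethyl-1,3,2-dioxaborolan-2-yl)benzoate
Conditions: [Ir(OMe)(cod)]2 (1.5 mol %), 4,4'-di-tert-butyl-2,2'-bipyridine (3 mol %), THF, 80 °C
Reagents that add atoms: none
Why: Iridium-catalysed aromatic C–H borylation is sterically governed, so only the hydrogen next to the small fluorine (the future C3a) should react, the other two being ortho to the ester or flanked by ester and methoxy.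

Step 2
Reactants: 3 methyl 4-fluoro-3-methoxy-5-(pinacolboryl)benzoate; 4 (Z)-1,2-dichloroethene (5 equiv)
Product: 5 methyl 3-[(Z)-2-chloroethenyl]-4-fluoro-5-methoxybenzoate
Conditions: Pd(PPh3)4 (5 mol %), K3PO4 (2 equiv), 1,4-dioxane/H2O, 60 °C, sealed tube
Reagents that add atoms: none
Why: Suzuki–Miyaura coupling at one C–Cl bond of the excess dihaloalkene proceeds with retention of the cis geometry, and the less reactive chloroalkene product should survive under the triphenylphosphine catalyst.

Step 3
Reactants: 5 methyl 3-[(Z)-2-chloroethenyl]-4-fluoro-5-methoxybenzoate; 6 2-(iodomethyl)-4,4,5,5-tetramethyl-1,3,2-dioxaborolane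
Product: 8 methyl 4-fluoro-3-methoxy-5-[(1Z)-3-(4,4,5,5-tetramethyl-1,3,2-dioxaborolan-2-yl)prop-1-en-1-yl]benzoate, via borylmethylzinc iodide 7 (not isolated)
Conditions: Zn dust (activated by 1,2-dibromoethane/Me3SiCl), THF, 23 °C; then 5, Pd(P(t-Bu)3)2 (3 mol %), THF/NMP, 50 °C
Reagents that add atoms: zinc dust, [Zn] (held only in intermediate 7)
Why: Negishi coupling of a boryl-substituted alkylzinc iodide with an alkenyl chloride is stereoretentive, so the Z geometry of 5 should pass into the allylboronate, and the neutral conditions spare the methyl ester.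

Step 4
Reactants: 8 the (Z)-γ-aryl allylboronate; 9 4-(benzyloxy)-3-methoxybenzaldehyde
Product: 11 methyl (2R,3R)-2-[4-(benzyloxy)-3-methoxyphenyl]-3-ethenyl-7-methoxy-2,3-dihydro-1-benzofuran-5-carboxylate, via pinacol borate 10 (not isolated)
Conditions: (R)-TRIP [(R)-3,3'-bis(2,4,6-triisopropylphenyl)-1,1'-binaphthalene-2,2'-diyl hydrogen phosphate] (10 mol %), 4 Å MS, toluene, −30 → 0 °C; then KOtBu (1.2 equiv), DMF, 0 → 23 °C, 0.02 M
Reagents that add atoms: none
Why: The phosphoric acid hydrogen-bonds to a boronate oxygen and the aldehyde adds to the γ-carbon of 8 through a closed six-membered chair transition state, which forms C2–C3 and leaves the O-boryl alkoxide 10; tert-butoxide then transfers to boron and the freed C2 alkoxide adds to C7a and expels fluoride through the anionic σ-adduct, which forms O1–C7a. The closest known reaction types are the chiral-phosphoric-acid-catalysed crotylboration of aryl aldehydes with pinacol boronates and the intramolecular SNAr etherification of fluoroarenes that carry a para acceptor. The furan ring closes in a 5-exo mode onto the fluorine-bearing aromatic carbon. C2 is set by the catalyst, (R)-TRIP being expected to expose the aldehyde face that gives the R carbinol, and C3 is set by the Z geometry of 8, which holds ring A axial in the chair and gives the syn adduct, hence the trans-2,3 ring after closure with retention at both centres. The step needs γ-attack (inherent to allylboronates) and a ring closure that outruns isomerisation of the allylic, benzylic C3–H and intermolecular attack on the ester, which the para ester at C5, the five-membered transition state, the near-stoichiometric base and high dilution should secure; any tert-butyl ester formed by exchange converges on 12 in step 5.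

Step 5
Reactants: 11 the dihydrobenzofuran methyl ester
Product: 12 {(2R,3R)-2-[4-(benzyloxy)-3-methoxyphenyl]-3-ethenyl-7-methoxy-2,3-dihydro-1-benzofuran-5-yl}methanol
Conditions: i-Bu2AlH (2.5 equiv), CH2Cl2, −78 → 0 °C; aq. potassium sodium tartrate
Reagents that add atoms: none
Why: Aluminium hydride reduction of the aryl ester should give the benzylic alcohol and leave the alkene, the benzyl ether and both stereocentres untouched.

Step 6
Reactants: 12 the benzylic alcohol
Product: 13 (2R,3R)-2-[4-(benzyloxy)-3-methoxyphenyl]-3-ethenyl-7-methoxy-2,3-dihydro-1-benzofuran-5-carbaldehyde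
Conditions: MnO2 (activated, 15 equiv), CH2Cl2, 23 °C
Reagents that add atoms: none
Why: Heterogeneous MnO2 oxidation is selective for the electron-rich benzylic alcohol and stops at the aldehyde.

Step 7
Reactants: 14 benzyl prop-2-yn-1-yl ether; 15 pinacolborane
Product: 16 2-[(1E)-3-(benzyloxy)prop-1-en-1-yl]-4,4,5,5-tetramethyl-1,3,2-dioxaborolane
Conditions: Cp2Zr(H)Cl (5 mol %), Et3N (10 mol %), neat, 60 °C
Reagents that add atoms: none
Why: Zirconocene-hydride-catalysed syn hydroboration of the terminal alkyne places boron on the terminal carbon and should give the E alkenylboronate.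

Step 8
Reactants: 16 the (E)-alkenylboronate
Product: 17 2-[(2E)-3-(benzyloxy)prop-2-en-1-yl]-4,4,5,5-tetramethyl-1,3,2-dioxaborolane
Conditions: [Ir(cod)(PPh2Me)2]PF6 (3 mol %, pre-activated with H2), THF, 23 °C
Reagents that add atoms: none
Why: Cationic-iridium-catalysed 1,3-hydrogen shift, the allyl ether to E-propenyl ether isomerisation, moves the double bond next to oxygen and should give the (E)-γ-alkoxyallylboronate.

Step 9
Reactants: 13 the C5 aldehyde; 17 the (E)-γ-benzyloxyallylboronate
Product: 19 (1S,2R)-2-(benzyloxy)-1-{(2R,3R)-2-[4-(benzyloxy)-3-methoxyphenyl]-3-ethenyl-7-methoxy-2,3-dihydro-1-benzofuran-5-yl}but-3-en-1-ol, via pinacol borate 18 (not isolated)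
Conditions: (R)-TRIP (5 mol %), 4 Å MS, toluene, −45 °C; aq. NaHCO3 work-up
Reagents that add atoms: none
Why: In this chiral-phosphoric-acid-catalysed alkoxyallylboration the chair transition state of the E boronate gives the anti (erythro) diol monoether, and the catalyst, acting on the same aldehyde face as in step 4, should set C7' as S and hence C8' as R, the remote ring stereocentres exerting no control.

Step 10
Reactants: 19 the bis-vinyl alcohol
Product: 21 (1S,2R)-2-(benzyloxy)-1-{(2R,3S)-2-[4-(benzyloxy)-3-methoxyphenyl]-3-(hydroxymethyl)-7-methoxy-2,3-dihydro-1-benzofuran-5-yl}propane-1,3-diol, via dialdehyde 20 (not isolated)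
Conditions: OsO4 (4 mol %), NaIO4 (6 equiv), 2,6-lutidine (4 equiv), 1,4-dioxane/H2O, 23 °C; extraction; then NaBH4, MeOH, 0 °C
Reagents that add atoms: osmium tetroxide, O=[Os](=O)(=O)=O (transfers oxygen to both alkenes); sodium periodate, [Na+].[O-]I(=O)(=O)=O (reoxidant and source of that oxygen)
Why: Lemieux–Johnson cleavage of both terminal alkenes followed by borohydride reduction should turn the two vinyl groups into the two hydroxymethyl groups without touching the electron-rich arenes, the lutidine buffer and prompt reduction guarding the two epimerisable aldehydes; no stereocentre is made or broken.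

Step 11
Reactants: 21 the dibenzyl ether
Product: 22 (1S,2R)-1-[(2R,3S)-2-(4-hydroxy-3-methoxyphenyl)-3-(hydroxymethyl)-7-methoxy-2,3-dihydro-1-benzofuran-5-yl]propane-1,2,3-triol (CNP0219585.3)
Conditions: H2 (1 atm), Pd/C (10 wt %), EtOAc/MeOH, 23 °C, stopped at full debenzylation
Reagents that add atoms: none
Why: Catalytic hydrogenolysis of the aryl benzyl ether and the alkyl benzyl ether should be faster under neutral conditions than cleavage of the ring C2–O1 bond or the C7' benzylic alcohol, so both benzyl groups leave with all four stereocentres retained.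

**Compound list**

1 | methyl 4-fluoro-3-methoxybenzoate | COC(=O)c1ccc(F)c(OC)c1 | starting material
2 | bis(pinacolato)diboron | CC1(C)OB(OC1(C)C)B1OC(C)(C)C(C)(C)O1 | starting material
3 | methyl 4-fluoro-3-methoxy-5-(4,4,5,5-tetramethyl-1,3,2-dioxaborolan-2-yl)benzoate | COC(=O)c1cc(OC)c(F)c(c1)B1OC(C)(C)C(C)(C)O1 | intermediate
4 | (Z)-1,2-dichloroethene | Cl/C=C\Cl | starting material
5 | methyl 3-[(Z)-2-chloroethenyl]-4-fluoro-5-methoxybenzoate | COC(=O)c1cc(OC)c(F)c(/C=C\Cl)c1 | intermediate
6 | 2-(iodomethyl)-4,4,5,5-tetramethyl-1,3,2-dioxaborolane | ICB1OC(C)(C)C(C)(C)O1 | starting material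
7 | [(4,4,5,5-tetramethyl-1,3,2-dioxaborolan-2-yl)methyl]zinc iodide | I[Zn]CB1OC(C)(C)C(C)(C)O1 | intermediate
8 | methyl 4-fluoro-3-methoxy-5-[(1Z)-3-(4,4,5,5-tetramethyl-1,3,2-dioxaborolan-2-yl)prop-1-en-1-yl]benzoate | COC(=O)c1cc(OC)c(F)c(/C=C\CB2OC(C)(C)C(C)(C)O2)c1 | intermediate
9 | 4-(benzyloxy)-3-methoxybenzaldehyde | COc1cc(C=O)ccc1OCc1ccccc1 | starting material
10 | methyl 3-{(1R,2R)-1-[4-(benzyloxy)-3-methoxyphenyl]-1-[(4,4,5,5-tetramethyl-1,3,2-dioxaborolan-2-yl)oxy]but-3-en-2-yl}-4-fluoro-5-methoxybenzoate | COc1cc([C@H](OB2OC(C)(C)C(C)(C)O2)[C@H](C=C)c2cc(C(=O)OC)cc(OC)c2F)ccc1OCc1ccccc1 | intermediate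
11 | methyl (2R,3R)-2-[4-(benzyloxy)-3-methoxyphenyl]-3-ethenyl-7-methoxy-2,3-dihydro-1-benzofuran-5-carboxylate | COc1cc([C@@H]2Oc3c(OC)cc(C(=O)OC)cc3[C@H]2C=C)ccc1OCc1ccccc1 | intermediate
12 | {(2R,3R)-2-[4-(benzyloxy)-3-methoxyphenyl]-3-ethenyl-7-methoxy-2,3-dihydro-1-benzofuran-5-yl}methanol | COc1cc([C@@H]2Oc3c(OC)cc(CO)cc3[C@H]2C=C)ccc1OCc1ccccc1 | intermediate
13 | (2R,3R)-2-[4-(benzyloxy)-3-methoxyphenyl]-3-ethenyl-7-methoxy-2,3-dihydro-1-benzofuran-5-carbaldehyde | COc1cc([C@@H]2Oc3c(OC)cc(C=O)cc3[C@H]2C=C)ccc1OCc1ccccc1 | intermediate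
14 | benzyl prop-2-yn-1-yl ether | C#CCOCc1ccccc1 | starting material
15 | pinacolborane | [H]B1OC(C)(C)C(C)(C)O1 | starting material
16 | 2-[(1E)-3-(benzyloxy)prop-1-en-1-yl]-4,4,5,5-tetramethyl-1,3,2-dioxaborolane | CC1(C)OB(/C=C/COCc2ccccc2)OC1(C)C | intermediate
17 | 2-[(2E)-3-(benzyloxy)prop-2-en-1-yl]-4,4,5,5-tetramethyl-1,3,2-dioxaborolane | CC1(C)OB(C/C=C/OCc2ccccc2)OC1(C)C | intermediate
18 | pinacol borate of 19 (O-boryl at C7', configuration as in 19) | COc1cc([C@@H]2Oc3c(OC)cc([C@H](OB4OC(C)(C)C(C)(C)O4)[C@H](OCc4ccccc4)C=C)cc3[C@H]2C=C)ccc1OCc1ccccc1 | intermediate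
19 | (1S,2R)-2-(benzyloxy)-1-{(2R,3R)-2-[4-(benzyloxy)-3-methoxyphenyl]-3-ethenyl-7-methoxy-2,3-dihydro-1-benzofuran-5-yl}but-3-en-1-ol | COc1cc([C@@H]2Oc3c(OC)cc([C@H](O)[C@H](OCc4ccccc4)C=C)cc3[C@H]2C=C)ccc1OCc1ccccc1 | intermediate
20 | (2S,3S)-2-(benzyloxy)-3-{(2R,3R)-2-[4-(benzyloxy)-3-methoxyphenyl]-3-formyl-7-methoxy-2,3-dihydro-1-benzofuran-5-yl}-3-hydroxypropanal (all centres spatially as in 19) | COc1cc([C@@H]2Oc3c(OC)cc([C@H](O)[C@H](OCc4ccccc4)C=O)cc3[C@H]2C=O)ccc1OCc1ccccc1 | intermediate
21 | (1S,2R)-2-(benzyloxy)-1-{(2R,3S)-2-[4-(benzyloxy)-3-methoxyphenyl]-3-(hydroxymethyl)-7-methoxy-2,3-dihydro-1-benzofuran-5-yl}propane-1,3-diol | COc1cc([C@@H]2Oc3c(OC)cc([C@H](O)[C@H](OCc4ccccc4)CO)cc3[C@H]2CO)ccc1OCc1ccccc1 | intermediate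
22 | (1S,2R)-1-[(2R,3S)-2-(4-hydroxy-3-methoxyphenyl)-3-(hydroxymethyl)-7-methoxy-2,3-dihydro-1-benzofuran-5-yl]propane-1,2,3-triol | COc1cc([C@@H]2Oc3c(OC)cc([C@H](O)[C@H](O)CO)cc3[C@H]2CO)ccc1O | target

**Count and risks**

Total step count: 11. Longest linear sequence: 9 steps (steps 1–6 and 9–11, from 1); steps 7 and 8 make the side-chain reagent 17.

Steps most likely to fail:

Step 4. The addition of the hindered (Z)-boronate under Brønsted acid catalysis may be slow and poorly face-selective. In the second stage, base-induced migration of the vinyl double bond or ester exchange may compete with ring closure.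

Step 3. Protodemetalation of the zinc reagent or sluggish transmetalation may allow loss of the Z geometry or further coupling of the allylboronate. The fallback sets out from 5 and couples it with commercial bis[(pinacolato)boryl]methane, activated as its methoxide adduct (Pd(P(t-Bu)3)2, NaOMe, 1,4-dioxane/MeOH, 23 °C). This is a deborylative Suzuki–Miyaura-type coupling of a geminal diboron in place of the organozinc, and it comes back at 8. No compound outside the list is made (F0).

Step 10. The β-hydroxy-α-benzyloxy aldehyde may undergo retro-aldol cleavage or epimerisation at C8', and the 3-formyl dihydrobenzofuran may epimerise or open by β-elimination before reduction. The fallback protects C7'–OH and separates the operations. It sets out from 19. Silylation (t-BuMe2SiOTf, 2,6-lutidine) should give the C7' tert-butyldimethylsilyl ether of 19 F1. Dihydroxylation (OsO4 cat., N-methylmorpholine N-oxide) should give the isolated bis-diol F2, a mixture at the two new carbinol carbons. Glycol cleavage (NaIO4, buffered aqueous THF) should give the silyl-protected dialdehyde F3 in the flask, and NaBH4 the C7' silyl ether of 21 F4. Bu4NF then comes back to the route at 21.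

**Further compounds**

F0 | step 3 | none | none
F1 | step 10 | C7' tert-butyldimethylsilyl ether of 19 | COc1cc([C@@H]2Oc3c(OC)cc([C@H](O[Si](C)(C)C(C)(C)C)[C@H](OCc4ccccc4)C=C)cc3[C@H]2C=C)ccc1OCc1ccccc1
F2 | step 10 | bis-diol from dihydroxylation of both vinyl groups of F1 (new carbinol centres undefined) | COc1cc([C@@H]2Oc3c(OC)cc([C@H](O[Si](C)(C)C(C)(C)C)[C@H](OCc4ccccc4)C(O)CO)cc3[C@H]2C(O)CO)ccc1OCc1ccccc1
F3 | step 10 | C7' tert-butyldimethylsilyl ether of dialdehyde 20 | COc1cc([C@@H]2Oc3c(OC)cc([C@H](O[Si](C)(C)C(C)(C)C)[C@H](OCc4ccccc4)C=O)cc3[C@H]2C=O)ccc1OCc1ccccc1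
F4 | step 10 | C7' tert-butyldimethylsilyl ether of 21 | COc1cc([C@@H]2Oc3c(OC)cc([C@H](O[Si](C)(C)C(C)(C)C)[C@H](OCc4ccccc4)CO)cc3[C@H]2CO)ccc1OCc1ccccc1
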